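**Retrosynthetic overview**

1. Target ⇒ benzyl ester hydrogenolysis ⇒ depside C(=O)–O disconnection into the ring A acid (2,4-dimethoxy-6-pentylbenzoic acid) and the ring B phenol (benzyl olivetolate).
2. Both aryl units ⇒ one common precursor, methyl olivetolate: ring A by double O-methylation and saponification; ring B by decarboxylative saponification to olivetol, ortho-carboxylation and benzyl ester formation.
3. Methyl olivetolate ⇒ oxidative aromatisation of methyl 2,4-dioxo-6-pentylcyclohexane-1-carboxylate.
4. Key C–C disconnection: intermolecular Michael addition of dimethyl malonate to (E)-non-3-en-2-one, followed in the same flask by intramolecular Claisen (Dieckmann) closure.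
5. Ring order: the carbocycle is built once (Michael, then Claisen), aromatised, divided into the ring A and ring B streams, and the two rings are joined last by esterification.

Assumption: the target has no stereocentre and no stereogenic double bond, so no enantiocontrol is needed; the racemic sp3 centres of the cyclohexane intermediates vanish on aromatisation.

**Route**

Step 1
Reactants: 1 dimethyl malonate; 2 (E)-non-3-en-2-one
Product: 4 methyl 2-hydroxy-4-oxo-6-pentylcyclohex-2-ene-1-carboxylate (racemic), via Michael adduct 3 (not isolated)
Conditions: NaOMe (1.1 equiv), MeOH, reflux, 3 h; then aq. HCl, 0 °C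
Reagents that add atoms: none
Why: The malonate anion adds 1,4 to the enone (intermolecular Michael addition) and the methyl-ketone enolate of the adduct then closes the six-membered ring on one ester (intramolecular Claisen/Dieckmann condensation), driven by formation of the stabilised sodium enolate of the cyclic β-diketone; the two new stereocentres are racemic and are erased in step 2.

Step 2
Reactants: 4 methyl 2-hydroxy-4-oxo-6-pentylcyclohex-2-ene-1-carboxylate
Product: 6 methyl olivetolate (methyl 2,4-dihydroxy-6-pentylbenzoate), via bromo enol 5 (not isolated)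
Conditions: Br2 (1.0 equiv), DMF, 0 °C, 1 h; then 80 °C, 16 h
Reagents that add atoms: none
Why: Electrophilic α-bromination of the enolised β-diketone followed by thermal dehydrobromination and tautomerisation (oxidative aromatisation of a cyclohexane-1,3-dione) gives the resorcinol ring and removes both stereocentres.

Step 3
Reactants: 6 methyl olivetolate
Product: 7 methyl 2,4-dimethoxy-6-pentylbenzoate
Conditions: MeI (4 equiv), K2CO3 (4 equiv), DMF, 50 °C, 16 h
Reagents that add atoms: iodomethane, CI
Why: Williamson ether synthesis (SN2 O-methylation of both phenoxides); excess MeI and warm DMF overcome the hydrogen-bonded 2-OH, and the methyl ester is inert.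

Step 4
Reactants: 7 methyl 2,4-dimethoxy-6-pentylbenzoate
Product: 8 2,4-dimethoxy-6-pentylbenzoic acid
Conditions: KOH (6 equiv), DMSO/H2O (4:1), 100 °C, 12 h; then 2 M HCl, 0 °C
Reagents that add atoms: potassium hydroxide, [K+].[OH-]
Why: Saponification (acyl substitution) of the di-ortho-substituted ester needs poorly solvated hydroxide in DMSO; aryl methyl ethers are untouched and cold acidification avoids protodecarboxylation.

Step 5
Reactants: 6 methyl olivetolate
Product: 10 olivetol (5-pentylbenzene-1,3-diol), via sodium olivetolate 9 (not isolated)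
Conditions: 10% aq. NaOH, reflux, N2, 4 h; then conc. HCl to pH 1, 80 °C, 1 h
Reagents that add atoms: none
Why: Saponification followed by the facile protodecarboxylation of a β-resorcylic acid (ipso protonation, loss of CO2) cleanly gives the free resorcinol, because the free acid cannot be intercepted from the ester under hydrolytic conditions.

Step 6
Reactants: 10 olivetol
Product: 11 olivetolic acid (2,4-dihydroxy-6-pentylbenzoic acid)
Conditions: MeOMgOCO2Me (2 M in DMF, 8 equiv), 120 °C, 3 h, N2; then 2 M HCl, 0 °C
Reagents that add atoms: methyl magnesium carbonate (MeOMgOCO2Me), CO[Mg]OC(=O)OC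
Why: Stiles carboxylation (a Kolbe–Schmitt-type ortho-carboxylation) of the magnesium phenoxide is pulled forward by the stable magnesium salicylate chelate, and cold acidic work-up releases the acid without decarboxylation.

Step 7
Reactants: 11 olivetolic acid
Product: 12 benzyl olivetolate (benzyl 2,4-dihydroxy-6-pentylbenzoate)
Conditions: BnBr (1.05 equiv), KHCO3 (1.2 equiv), DMF, rt, 16 h
Reagents that add atoms: benzyl bromide, BrCc1ccccc1
Why: Bicarbonate deprotonates only the carboxylic acid, so SN2 O-alkylation gives the benzyl ester selectively and leaves both phenols free, at a temperature where the acid does not decarboxylate.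

Step 8
Reactants: 8 2,4-dimethoxy-6-pentylbenzoic acid; 12 benzyl olivetolate
Product: 14 benzyl 4-[(2,4-dimethoxy-6-pentylbenzoyl)oxy]-2-hydroxy-6-pentylbenzoate, via mixed trifluoroacetic anhydride 13 (not isolated)
Conditions: (CF3CO)2O (4 equiv), toluene, rt, 6 h
Reagents that add atoms: none
Why: Mixed-anhydride esterification: the hindered, electron-rich acid ionises readily to an aroyl cation equivalent that acylates the free 4-OH, while the 2-OH is deactivated by its hydrogen bond to the benzyl ester carbonyl.

Step 9
Reactants: 14 benzyl 4-[(2,4-dimethoxy-6-pentylbenzoyl)oxy]-2-hydroxy-6-pentylbenzoate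
Product: 15 2-hydroxy-4-[(2,4-dimethoxy-6-pentylbenzoyl)oxy]-6-pentylbenzoic acid (target)
Conditions: H2 (1 atm), 10% Pd/C, EtOAc, rt, 2 h
Reagents that add atoms: none
Why: Catalytic hydrogenolysis cleaves only the benzylic C–O bond; the aryl ester link, the aryl methyl ethers and the arene rings are inert under these neutral conditions.

**Compound list**

1 | dimethyl malonate (dimethyl propanedioate) | COC(=O)CC(=O)OC | starting material
2 | (E)-non-3-en-2-one | CCCCC/C=C/C(C)=O | starting material
3 | dimethyl 2-(2-oxononan-4-yl)propanedioate (Michael adduct, racemic, not isolated) | CCCCCC(CC(C)=O)C(C(=O)OC)C(=O)OC | intermediate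
4 | methyl 2-hydroxy-4-oxo-6-pentylcyclohex-2-ene-1-carboxylate (enol form of methyl 2,4-dioxo-6-pentylcyclohexane-1-carboxylate; racemic, C1/C6 configuration not controlled) | CCCCCC1CC(=O)C=C(O)C1C(=O)OC | intermediate
5 | methyl 3-bromo-2-hydroxy-4-oxo-6-pentylcyclohex-2-ene-1-carboxylate (racemic, not isolated) | CCCCCC1CC(=O)C(Br)=C(O)C1C(=O)OC | intermediate
6 | methyl olivetolate (methyl 2,4-dihydroxy-6-pentylbenzoate) | CCCCCc1cc(O)cc(O)c1C(=O)OC | intermediate
7 | methyl 2,4-dimethoxy-6-pentylbenzoate | CCCCCc1cc(OC)cc(OC)c1C(=O)OC | intermediate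
8 | 2,4-dimethoxy-6-pentylbenzoic acid | CCCCCc1cc(OC)cc(OC)c1C(=O)O | intermediate
9 | sodium 2,4-dihydroxy-6-pentylbenzoate (sodium olivetolate, drawn as the carboxylate salt, not isolated) | CCCCCc1cc(O)cc(O)c1C(=O)[O-].[Na+] | intermediate
10 | olivetol (5-pentylbenzene-1,3-diol) | CCCCCc1cc(O)cc(O)c1 | intermediate
11 | olivetolic acid (2,4-dihydroxy-6-pentylbenzoic acid) | CCCCCc1cc(O)cc(O)c1C(=O)O | intermediate
12 | benzyl olivetolate (benzyl 2,4-dihydroxy-6-pentylbenzoate) | CCCCCc1cc(O)cc(O)c1C(=O)OCc1ccccc1 | intermediate
13 | 2,4-dimethoxy-6-pentylbenzoic trifluoroacetic anhydride (not isolated) | CCCCCc1cc(OC)cc(OC)c1C(=O)OC(=O)C(F)(F)F | intermediate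
14 | benzyl 4-[(2,4-dimethoxy-6-pentylbenzoyl)oxy]-2-hydroxy-6-pentylbenzoate | CCCCCc1cc(OC(=O)c2c(CCCCC)cc(OC)cc2OC)cc(O)c1C(=O)OCc1ccccc1 | intermediate
15 | 2-hydroxy-4-[(2,4-dimethoxy-6-pentylbenzoyl)oxy]-6-pentylbenzoic acid (achiral) | CCCCCc1cc(OC(=O)c2c(CCCCC)cc(OC)cc2OC)cc(O)c1C(=O)O | target

**Step count**

Total steps: 9. Longest linear sequence: 7 (steps 1, 2, 5, 6, 7, 8, 9); the ring A branch (steps 3 and 4) joins at step 8.

**Steps most likely to fail, with fallbacks**

Step 2 (aromatisation). Risks are over-bromination of the electron-rich resorcinol, incomplete dehydrobromination and partial loss of the ester at higher temperature. The fallback sets out from 4 and comes back at 6. Instead of aiming for monobromination, 4 is deliberately over-brominated with Br2 (3 equiv) in AcOH at rt then 60 °C, which aromatises and ring-brominates in one operation to give crystalline methyl 3,5-dibromo-2,4-dihydroxy-6-pentylbenzoate F1. Both aryl C–Br bonds are then removed by hydrogenolysis (H2, 10% Pd/C, NaOAc, MeOH, rt) to give 6.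

Step 6 (carboxylation of olivetol). Risks are the equilibrium nature of the reaction, sensitivity to the quality of MeOMgOCO2Me, a possible regioisomeric 2,6-dihydroxy-4-pentylbenzoic acid, and decarboxylation on work-up. The fallback sets out from 10 (with 8) and comes back at 15, replacing the carboxyl group by an aldehyde that is oxidised at the end. Vilsmeier–Haack formylation of 10 (POCl3, DMF, 0 °C to rt) gives the aryl iminium chloride N-[(2,4-dihydroxy-6-pentylphenyl)methylidene]-N-methylmethanaminium chloride F2, which the aqueous NaOAc work-up hydrolyses to 2,4-dihydroxy-6-pentylbenzaldehyde F3. Coupling F3 with acid 8 under the conditions of step 8 ((CF3CO)2O, toluene, rt, via 13) gives 4-formyl-3-hydroxy-5-pentylphenyl 2,4-dimethoxy-6-pentylbenzoate F4. Pinnick oxidation (NaClO2, H2NSO3H, aq. dioxane, 0 °C) converts the aldehyde to the acid 15 directly, making steps 7 and 9 unnecessary.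

Step 8 (depside esterification). Risks are the steric hindrance of the di-ortho-substituted acid, competing O-trifluoroacetylation or C-acylation of the resorcinol ring, and some acylation at the 2-OH. The fallback sets out from 8 (with 12) and comes back at 14, changing from in-situ acidic activation to a discrete acyl chloride and a phenoxide nucleophile. Acid 8 is converted with (COCl)2 and catalytic DMF in CH2Cl2 at rt to 2,4-dimethoxy-6-pentylbenzoyl chloride F5, which is freed of volatiles. F5 is then added to 12 and K2CO3 in acetone (rt to 40 °C), where the more acidic, non-chelated 4-OH is selectively deprotonated and acylated to give 14.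

**Further compounds**

F1 | step 2 | methyl 3,5-dibromo-2,4-dihydroxy-6-pentylbenzoate | CCCCCc1c(Br)c(O)c(Br)c(O)c1C(=O)OC
F2 | step 6 | N-[(2,4-dihydroxy-6-pentylphenyl)methylidene]-N-methylmethanaminium chloride | CCCCCc1cc(O)cc(O)c1C=[N+](C)C.[Cl-]
F3 | step 6 | 2,4-dihydroxy-6-pentylbenzaldehyde | CCCCCc1cc(O)cc(O)c1C=O
F4 | step 6 | 4-formyl-3-hydroxy-5-pentylphenyl 2,4-dimethoxy-6-pentylbenzoate | CCCCCc1cc(OC(=O)c2c(CCCCC)cc(OC)cc2OC)cc(O)c1C=O
F5 | step 8 | 2,4-dimethoxy-6-pentylbenzoyl chloride | CCCCCc1cc(OC)cc(OC)c1C(Cl)=O
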